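**Assumptions (one line each).**
- Drimane numbering is used: C11 is on C9 and C12 is on C8. The target is the natural-series drimane (10β-Me, 5α-H), which matches (+)-sclareolide, so 1β,6α-diacetoxy-9α-hydroxydrim-7-ene-11,12-dial is the structure planned.
- Compound 2 is a mixture of C11 epimers, which converge in step 2.

## Retrosynthetic overview
1. The C11 and C12 aldehydes come from late oxidations: C12 methyl by SeO2 and C11 CH2OH by TEMPO. The 6α-OAc is installed last, after the 6α,9α-diol is revealed.
2. The cis-6α,9α-dioxygenated Δ7 unit comes from singlet-oxygen [4+2] addition to a Δ6,8-diene. The α-face is selected by the 10β-Me, as in ergosterol peroxide, and the O–O bond is then reduced.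
3. The 1β-oxygen comes from a C11-alkoxy-radical 1,5-HAT onto peri H-1β (hypoiodite cyclisation), followed by acetolysis of the peri ether.
4. Drimenol comes from (+)-sclareolide by α-hydroxylation and oxidative loss of the lactone carbonyl carbon (labdane C12).
5. No ring is built. Both rings, C5 and C10 are in the chiral-pool terpenoid. The only new rings are transient: the peri-THF in step 4 and the endoperoxide in step 8.

## Route

**Step 1**
Reactants: 1 (+)-sclareolide
Product: 2 11-hydroxysclareolide (C11 epimeric mixture)
Conditions: LDA, THF, −78 °C; then Davis oxaziridine, −78 → 0 °C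
Reagents that add atoms: 2-(phenylsulfonyl)-3-phenyloxaziridine, O=S(=O)(c1ccccc1)N1OC1c1ccccc1 (O donor)
Why: Lactone enolate α-hydroxylation (Davis oxidation) occurs at the only acidic CH2, C11. The new carbinol stereocentre is irrelevant because it is destroyed in step 2.

**Step 2**
Reactants: 2
Product: 3 drim-8-en-11-al
Conditions: Pb(OAc)4, PhH, 80 °C; then TsOH·H2O (cat.), 80 °C
Reagents that add atoms: none
Why: Pb(IV) glycol-type cleavage of the α-hydroxy lactone gives the C11 aldehyde and an alkoxycarbonyl radical. This loses CO2 to a C8 radical, which is oxidised and eliminates. Acid then equilibrates the alkene into the conjugated tetrasubstituted enal, erasing the sclareolide C9 centre (reset in step 8).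

**Step 3**
Reactants: 3
Product: 4 drim-8-en-11-ol (drimenol)
Conditions: NaBH4, CeCl3·7H2O, MeOH, 0 °C
Reagents that add atoms: none
Why: Luche 1,2-reduction of the enal gives the primary allylic alcohol needed as the radical precursor.

**Step 4**
Reactants: 4
Product: 5 1β,11-epoxydrim-8-ene (peri-fused THF ether, O bridging C1 and C11)
Conditions: PhI(OAc)2, I2, cyclohexane, visible light (tungsten lamp), 30 °C
Reagents that add atoms: none
Why: Proposed new method: the C11 alkoxy radical from the hypoiodite sits peri and parallel to the equatorial β H-1, so a six-membered 1,5-HAT gives a C1 radical. This is oxidised or iodinated and captured by the same oxygen, which can only reach the β face, so the C1–O bond is 1β. The closest known reaction is the Suárez hypoiodite remote functionalisation (11β-OH steroid → 18/19-ethers), here applied to a secondary peri C–H of a drimenol. Competing H-abstraction from the C15 methyl is expected to be disfavoured by the weaker secondary C–H and the near-coplanar peri arrangement in the Δ8 system.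

**Step 5**
Reactants: 5
Product: 6 1β,11-diacetoxydrim-8-ene
Conditions: Ac2O, BF3·OEt2, CH2Cl2, 0 °C
Reagents that add atoms: acetic anhydride, CC(=O)OC(C)=O
Why: Lewis-acid acetolysis of the ether cleaves the allylic C11–O bond selectively (SN1/SN2 at primary C11). The C1–O bond stays, so the 1β centre is retained as the acetate.

**Step 6**
Reactants: 6
Product: 7 1β,11-diacetoxy-7α-bromodrim-8-ene
Conditions: NBS, AIBN, CCl4, hv (tungsten lamp), reflux
Reagents that add atoms: N-bromosuccinimide, O=C1CCC(=O)N1Br
Why: Wohl–Ziegler allylic bromination at the ring CH2 (C7) follows the steroid Δ5 → 7-bromo precedent, with axial (α) bromide.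

**Step 7**
Reactants: 7
Product: 8 1β,11-diacetoxydrim-6,8-diene
Conditions: 2,4,6-collidine, xylene, 140 °C
Reagents that add atoms: none
Why: E2 dehydrobromination of the axial 7α-Br with the anti-periplanar axial H-6β gives the homoannular conjugated diene, as in the 7-dehydrocholesterol synthesis.

**Step 8**
Reactants: 8
Product: 9 6α,9α-epidioxy-1β,11-diacetoxydrim-7-ene
Conditions: O2, TPP (cat.), visible light, CH2Cl2, −10 °C
Reagents that add atoms: dioxygen, O=O
Why: Schenck singlet-oxygen [4+2] cycloaddition adds suprafacially across C6/C9. The axial 10β-Me blocks the β face, so both C–O bonds form on the α face (ergosterol → 5α,8α-peroxide precedent). This sets 6α-O and 9α-O cis and pushes C11 to the β side, creating two stereocentres and shifting the alkene to C7=C8.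

**Step 9**
Reactants: 9
Product: 10 1β,11-diacetoxydrim-7-ene-6α,9α-diol
Conditions: thiourea, MeOH, 25 °C
Reagents that add atoms: none
Why: Thiourea reduces the endoperoxide O–O bond to the cis-1,4-diol with retention at both carbons. It is neutral, so base-induced Kornblum–DeLaMare cleavage to the 6-ketone is avoided.

**Step 10**
Reactants: 10
Product: 11 1β-acetoxydrim-7-ene-6α,9α,11-triol
Conditions: K2CO3, MeOH, 0 °C
Reagents that add atoms: none
Why: Mild methanolysis removes the primary C11 acetate faster than the hindered equatorial 1β-acetate, with no stereocentre involved.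

**Step 11**
Reactants: 11
Product: 12 1β-acetoxy-6α,9α-dihydroxydrim-7-en-11-al
Conditions: TEMPO (10 mol%), PhI(OAc)2, CH2Cl2, 25 °C
Reagents that add atoms: none
Why: TEMPO/BAIB oxidation is selective for the primary alcohol, giving the α-hydroxy aldehyde. C9 has no α-H, so there is no epimerisation.

**Step 12**
Reactants: 12
Product: 13 1β,6α-diacetoxy-9α-hydroxydrim-7-en-11-al
Conditions: Ac2O, DMAP, Et3N, CH2Cl2, 0 °C
Reagents that add atoms: acetic anhydride, CC(=O)OC(C)=O
Why: The unhindered secondary allylic 6α-OH is acetylated, while the tertiary 9α-OH is left free by sterics.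

**Step 13**
Reactants: 13
Product: 14 1β,6α-diacetoxy-9α-hydroxydrim-7-ene-11,12-dial
Conditions: SeO2, 1,4-dioxane, 90 °C
Reagents that add atoms: selenium dioxide, O=[Se]=O
Why: Riley allylic oxidation acts on the only oxidisable allylic position, the C8 methyl (C12), since C9 has no H and C6 carries OAc. The product is the conjugated enal, and no stereocentre is touched.

## Compound list
1 | (+)-sclareolide | O=C1C[C@@H]2[C@@]3(C)CCCC(C)(C)[C@@H]3CC[C@@]2(C)O1 | starting material
2 | 11-hydroxysclareolide (C11 epimers) | O=C1C(O)[C@@H]2[C@@]3(C)CCCC(C)(C)[C@@H]3CC[C@@]2(C)O1 | intermediate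
3 | drim-8-en-11-al | O=CC1=C(C)CC[C@H]2C(C)(C)CCC[C@]12C | intermediate
4 | drim-8-en-11-ol (drimenol) | OCC1=C(C)CC[C@H]2C(C)(C)CCC[C@]12C | intermediate
5 | 1β,11-epoxydrim-8-ene | CC1=C2CO[C@@H]3CCC(C)(C)[C@@H]([C@@]23C)CC1 | intermediate
6 | 1β,11-diacetoxydrim-8-ene | CC(=O)OCC1=C(C)CC[C@H]2C(C)(C)CC[C@@H](OC(C)=O)[C@]12C | intermediate
7 | 1β,11-diacetoxy-7α-bromodrim-8-ene | CC(=O)OCC1=C(C)[C@H](Br)C[C@H]2C(C)(C)CC[C@@H](OC(C)=O)[C@]12C | intermediate
8 | 1β,11-diacetoxydrim-6,8-diene | CC(=O)OCC1=C(C)C=C[C@H]2C(C)(C)CC[C@@H](OC(C)=O)[C@]12C | intermediate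
9 | 6α,9α-epidioxy-1β,11-diacetoxydrim-7-ene | CC(=O)OC[C@@]12OO[C@@H](C=C1C)[C@H]3C(C)(C)CC[C@@H](OC(C)=O)[C@]23C | intermediate
10 | 1β,11-diacetoxydrim-7-ene-6α,9α-diol | CC(=O)OC[C@@]1(O)C(C)=C[C@H](O)[C@H]2C(C)(C)CC[C@@H](OC(C)=O)[C@]12C | intermediate
11 | 1β-acetoxydrim-7-ene-6α,9α,11-triol | OC[C@@]1(O)C(C)=C[C@H](O)[C@H]2C(C)(C)CC[C@@H](OC(C)=O)[C@]12C | intermediate
12 | 1β-acetoxy-6α,9α-dihydroxydrim-7-en-11-al | O=C[C@@]1(O)C(C)=C[C@H](O)[C@H]2C(C)(C)CC[C@@H](OC(C)=O)[C@]12C | intermediate
13 | 1β,6α-diacetoxy-9α-hydroxydrim-7-en-11-al | O=C[C@@]1(O)C(C)=C[C@H](OC(C)=O)[C@H]2C(C)(C)CC[C@@H](OC(C)=O)[C@]12C | intermediate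
14 | 1β,6α-diacetoxy-9α-hydroxydrim-7-ene-11,12-dial | CC(=O)O[C@H]1C=C(C=O)[C@](O)(C=O)[C@@]2(C)[C@H](OC(C)=O)CCC(C)(C)[C@H]12 | target

## Summary
Total steps: 13. Longest linear sequence: 13 (all steps are linear from 1).

**Three steps most likely to fail**

1. **Step 4 (proposed new peri 1,5-HAT/etherification).**
   - Risks: H-abstraction from the C15 methyl instead of H-1β, or iodination of the tetrasubstituted alkene.
   - Fallback: Barton nitrite relay on 4 (t-BuONO, then hv in toluene). NO capture gives the C1 oxime, which is cleaved (NaNO2/AcOH) to the 1-ketone. NaBH4 then delivers hydride from the α face to give 1β-OH. Ac2O/py gives 6, rejoining the route at Step 6.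

2. **Step 7 (regioselective C7 bromination/elimination to the 6,8-diene).**
   - Risk: competing bromination at C11 or C12.
   - Fallback: allylic oxidation of 6 at C7 (CrO3·3,5-dimethylpyrazole) to the 7-oxo enone. KHMDS/PhNTf2 then gives the dienyl triflate, and Pd(OAc)2/PPh3/HCO2H/Et3N reduction gives diene 8.

3. **Step 13 (SeO2 on the polyfunctional 13).**
   - Risks: over-oxidation, or allylic transposition of the tertiary 9-OH.
   - Fallback: radical allylic bromination of 13 (NBS, hv), then Kornblum oxidation (DMSO, NaHCO3, 90 °C) of the C12 bromide to the enal.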